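Ring A carries its bromines at C3 and C5. They are meta to the C1 hydroxyl, so phenol-directed bromination cannot reach them, but both carbons are ortho neighbours of the unsubstituted C4. Everything rests on disconnecting C3–Br and C5–Br from a ring A that bears a sacrificial amino group at C4 and a nitro group at C1 as the masked hydroxyl. In this precursor, 3-(2,4-dibromophenoxy)-4-nitroaniline 3, the amine (ortho), the nitro group (meta) and the C2 ether oxygen (ortho and para) all point to C3 and C5. Br2 should therefore set both halogens in one operation. One SNAr leads to 3; deamination, nitro reduction and diazonium hydrolysis finish the target.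

Key step: step 2

Remark on numbering: ring A keeps the target numbering throughout (C1 oxygen or its nitrogen precursor, C2 ether carbon, C3 Br, C4 H, C5 Br, C6 H), and ring B positions are primed. Systematic names use their own locants: aniline locants 1, 2, 3, 4, 5, 6 of compounds 3 and 5 are ring A C4, C3, C2, C1, C6, C5. The target is achiral, so no stereocentre has to be set.

Step 1
Reactants: 1 3-fluoro-4-nitroaniline; 2 2,4-dibromophenol
Product: 3 3-(2,4-dibromophenoxy)-4-nitroaniline
Conditions: K2CO3 (1.5 equiv), DMSO, 100 °C
Reagents that add atoms: none
Why: Nucleophilic aromatic substitution (SNAr, addition–elimination): the phenoxide of 2 adds to the fluorine-bearing carbon, the ortho nitro group stabilises the Meisenheimer complex and fluoride leaves, while the amino nitrogen of 1, conjugated with the para nitro group, is too weak a nucleophile to compete and the bromines of 2 sit on an unactivated ring.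

Step 2
Reactants: 3 3-(2,4-dibromophenoxy)-4-nitroaniline
Product: 5 2,6-dibromo-3-(2,4-dibromophenoxy)-4-nitroaniline, via C5 monobromide 4 (not isolated)
Conditions: Br2 (2.2 equiv), AcOH, 25 to 55 °C
Reagents that add atoms: bromine, BrBr
Why: Each C–Br bond forms by electrophilic aromatic substitution, in which Br2 attacks a carbon ortho to the amino group, the arenium ion is stabilised in its iminium form by the nitrogen lone pair, and proton loss restores the aromatic ring. The closest known reaction type is the 2,6-dibromination of 4-nitroanilines with Br2 in AcOH. No ring is closed and no stereocentre is created. The step needs C3 and C5 to react in preference to C6 of ring A and C6' of ring B, and the substrate secures this because the C4 amine (ortho), the C1 nitro group (meta) and the C2 ether oxygen (ortho to C3, para to C5) converge on the same two carbons, whereas C6 is ortho to the nitro group and meta to both donors. Ring B is deactivated by its two bromines and its oxygen lone pair is drawn toward the nitroarene, so C6' should stay untouched in the absence of a Lewis acid. The open C5 should react first to give 4 and the crowded C3, between NH2 and the aryloxy group, second, which is why a slight excess of Br2 and gentle warming are planned.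

Step 3
Reactants: 5 2,6-dibromo-3-(2,4-dibromophenoxy)-4-nitroaniline
Product: 7 1,5-dibromo-2-(2,4-dibromophenoxy)-3-nitrobenzene, via diazonium hydrogen sulfate 6 (not isolated)
Conditions: NaNO2 (portionwise), conc. H2SO4, EtOH, 75–80 °C
Reagents that add atoms: none
Why: Hydrodediazoniation (reductive deamination): the weakly basic amine is diazotised in strongly acidic ethanol and the very electron-poor diazonium ion 6 is reduced by ethanol with loss of N2, the standard deamination of 2,6-dibromo-4-nitroanilines, in which electron-withdrawing groups favour reduction over aryl ethyl ether formation and chloride-free acid rules out halogen exchange at the activated ortho carbons.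

Step 4
Reactants: 7 1,5-dibromo-2-(2,4-dibromophenoxy)-3-nitrobenzene
Product: 8 3,5-dibromo-2-(2,4-dibromophenoxy)aniline
Conditions: Fe powder (5 equiv), AcOH, EtOH/H2O, 70 °C
Reagents that add atoms: none
Why: Béchamp-type reduction: stepwise electron transfer from zerovalent iron and protonation by AcOH take the nitro group through the nitroso and hydroxylamine stages to the amine, and the method is known to spare aryl bromides and diaryl ethers, which catalytic hydrogenation would put at risk.

Step 5
Reactants: 8 3,5-dibromo-2-(2,4-dibromophenoxy)aniline
Product: 10 3,5-dibromo-2-(2,4-dibromophenoxy)phenol, via diazonium hydrogen sulfate 9 (not isolated)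
Conditions: NaNO2 (1.1 equiv), conc. H2SO4, AcOH, 0–10 °C; then dropwise into 60% aq H2SO4/1,2-dichlorobenzene, 130 °C
Reagents that add atoms: water, O
Why: Diazotisation followed by thermal hydrolysis of the diazonium salt (dediazoniation of SN1 type through the aryl cation): nitrosylsulfuric acid copes with the weakly basic amine, hydrogen sulfate is a poor nucleophile so that water captures C1, and slow addition to the hot two-phase mixture keeps the diazonium concentration low and moves 10 into the organic layer, a protocol established for 2-(2,4-dihalophenoxy)anilines.

Compound list
1 | 3-fluoro-4-nitroaniline | Nc1ccc([N+](=O)[O-])c(F)c1 | starting material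
2 | 2,4-dibromophenol | Oc1ccc(Br)cc1Br | starting material
3 | 3-(2,4-dibromophenoxy)-4-nitroaniline | Nc1ccc([N+](=O)[O-])c(Oc2ccc(Br)cc2Br)c1 | intermediate
4 | 2-bromo-5-(2,4-dibromophenoxy)-4-nitroaniline (bromine at ring A C5) | Nc1cc(Oc2ccc(Br)cc2Br)c([N+](=O)[O-])cc1Br | intermediate
5 | 2,6-dibromo-3-(2,4-dibromophenoxy)-4-nitroaniline | Nc1c(Br)cc([N+](=O)[O-])c(Oc2ccc(Br)cc2Br)c1Br | intermediate
6 | 2,6-dibromo-3-(2,4-dibromophenoxy)-4-nitrobenzenediazonium hydrogen sulfate | N#[N+]c1c(Br)cc([N+](=O)[O-])c(Oc2ccc(Br)cc2Br)c1Br.OS(=O)(=O)[O-] | intermediate
7 | 1,5-dibromo-2-(2,4-dibromophenoxy)-3-nitrobenzene | O=[N+]([O-])c1cc(Br)cc(Br)c1Oc1ccc(Br)cc1Br | intermediate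
8 | 3,5-dibromo-2-(2,4-dibromophenoxy)aniline | Nc1cc(Br)cc(Br)c1Oc1ccc(Br)cc1Br | intermediate
9 | 3,5-dibromo-2-(2,4-dibromophenoxy)benzenediazonium hydrogen sulfate | N#[N+]c1cc(Br)cc(Br)c1Oc1ccc(Br)cc1Br.OS(=O)(=O)[O-] | intermediate
10 | 3,5-dibromo-2-(2,4-dibromophenoxy)phenol | Oc1cc(Br)cc(Br)c1Oc1ccc(Br)cc1Br | target

Total step count: 5
Longest linear sequence: 5 steps

Steps most likely to fail

Step 5. Three things may go wrong:
- The electron-poor diazonium ion may lose N2 only under forcing heat.
- The reactive C1 centre may then attack C6' of ring B intramolecularly (Pschorr-type ring closure) instead of being captured by water.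
- Azo coupling with phenol already formed may consume material.

The fallback sets out from 8 and makes the C–O bond by boron-to-oxygen migration instead of cation capture. A metal-free Sandmeyer-type borylation (tBuONO, B2pin2, MeCN, 25 to 80 °C) should give the pinacol boronate 2-[3,5-dibromo-2-(2,4-dibromophenoxy)phenyl]-4,4,5,5-tetramethyl-1,3,2-dioxaborolane F1. Oxidation with H2O2 and NaOH in THF at 0 °C, which leaves aryl bromides alone, comes back to the route at 10.

Step 2. The second bromination at the crowded C3 may stall at the monobromide stage. Harsher conditions used to push it may start substitution at C6' of ring B. The fallback sets out from 1 and reverses the order of bromination and ether formation. Br2 in AcOH should convert 1 into 2,6-dibromo-3-fluoro-4-nitroaniline F2, where the small fluorine leaves the flanked carbon accessible and no second arene is present. SNAr of F2 with 2 (K2CO3, DMSO, 90–110 °C) then displaces only the fluorine, the one halogen ortho to the nitro group (both bromines are meta to it). This comes back to the route at 5.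

Step 1. The para amino group feeds electron density into the nitro group and weakens its activation of the C–F carbon. The phenoxide is also weak and ortho-hindered, so the substitution may be slow and long heating may degrade the aniline. The fallback sets out from 2 and forms the ether on a ring that does not yet carry nitrogen at C4. The potassium phenoxide of 2 (KOtBu, toluene, 25–60 °C) should react with purchased 2,4-difluoronitrobenzene F3 at the ortho fluorine, since a non-polar solvent keeps the ion pair associated with the nitro oxygen. This gives 2,4-dibromo-1-(5-fluoro-2-nitrophenoxy)benzene F4. Ammonia (NH3, DMSO, sealed vessel, 80–100 °C) then displaces the remaining para fluorine, a far better leaving group than the aryloxide, and comes back to the route at 3.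

Further compounds
F1 | step 5 | 2-[3,5-dibromo-2-(2,4-dibromophenoxy)phenyl]-4,4,5,5-tetramethyl-1,3,2-dioxaborolane | CC1(C)OB(OC1(C)C)c1cc(Br)cc(Br)c1Oc1ccc(Br)cc1Br
F2 | step 2 | 2,6-dibromo-3-fluoro-4-nitroaniline | Nc1c(Br)cc([N+](=O)[O-])c(F)c1Br
F3 | step 1 | 2,4-difluoronitrobenzene (purchased) | O=[N+]([O-])c1ccc(F)cc1F
F4 | step 1 | 2,4-dibromo-1-(5-fluoro-2-nitrophenoxy)benzene | O=[N+]([O-])c1ccc(F)cc1Oc1ccc(Br)cc1Br
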